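## Analysis of the target

Target 27 is a 1,2-dioxane. For the discussion its atoms are numbered O1–O2–C3–C4–C5–C6, with the acetic acid arm on C6 as C7 (CH2) and C8 (CO2H); systematic names further down use IUPAC locants, where the ketal carbon is position 6 and the CH carbon position 3. C3 is a peroxyketal carbon carrying a methoxy group and a sixteen-carbon chain: three methylenes, a C≡C, an (E)-C=C, seven methylenes and a methyl ketone. There are two stereocenters, C6 (S) and C3 (R), with the methoxy group and the CH2CO2H arm cis. In the chair the methoxy group is therefore axial (anomeric stabilisation) and both carbon substituents are equatorial, which is the thermodynamically preferred arrangement. Only C6 needs absolute control; C3 can be left to equilibration through the ring peroxycarbenium ion. The sensitive groups are the O–O bond (phosphines, low-valent metals, hydrides, hydrogenation), the C6–H and the β-peroxy carboxyl unit (base-induced Kornblum–DeLaMare cleavage and E1cB ring opening), the acid-labile peroxyketal, the enyne (ozone, electrophiles) and the enolisable methyl ketone. The difficulty is to build a peroxide ring with a defined secondary C–O stereocenter and then carry it through a C–C bond formation that attaches an unsaturated, ketone-bearing chain. The route rests on the 1,6-relationship of C3 (ketone oxidation level) and C8 (carboxyl): C3 to C8 are the six carbons of a cyclohexene whose C3=C8 bond has been cleaved, and C6, the 4-position of that ring, holds a hydroperoxide placed to close on C3.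

## Retrosynthetic reasoning

**27 ⇒ 26 ⇒ 21 + 25.** After trivial ester hydrolysis (27 from 26), the side chain is cut between its alkyne and alkene carbons. The enyne alkene would not survive the ozonolysis planned for the ring, and the methyl ketone would not survive amide bases, organozinc reagents, alkoxide, or the acidic peroxide exchange, where it would form peroxyketals of its own. Cutting here leaves only a small, robust alkyne handle on the peroxide fragment 21 and puts the ketone and the (E)-alkene into iodide 25. The forward reaction is a Sonogashira coupling that must tolerate a dialkyl peroxyketal. Iodide 25 goes back through aldehyde 24 to alkene 22: one carbon is excised by ozonolysis and returned as the CHI unit.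

**21 ⇒ 20 ⇒ 19.** The alkyne of 21 is unmasked from silane 20. In 20 the C3–OMe bond and the ester C–O bond are disconnected to the hydroperoxy ketal acid 19. Hydroperoxy and methoxy ketals ionise to the same ring peroxycarbenium ion, so the exchange is reversible and thermodynamic control delivers the axial methoxy group. The gain is that C3 never has to be set kinetically, and any epimer mixture formed earlier converges here.

**19 ⇒ 18 ⇒ 15 (key disconnection).** Acid 19 comes from aldehyde 18 by oxidation. In 18 the C3–O2 bond is cut and C3 and C8 are rejoined as a double bond, which gives cyclohexenyl hydroperoxide 15. This is preferred to cutting C6–O1, which would mean a ring-closing SN2 with a stereochemical burden. It is also preferred to assembling the ring from two fragments, because one carbocycle supplies all six carbons C3–C8, releases C8 at the aldehyde level and leaves no extra unsaturation in the ring. The forward step must cleave the alkene so that the carbonyl oxide sits on C3 and is captured by the C6 hydroperoxide faster than by the tethered aldehyde.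

**15 ⇒ 14 ⇒ 9 + 12; 9 ⇒ 8 ⇒ 7.** The C6–O bond of 15 is formed by SN2 displacement, so 15 is traced through peroxyketal 14 to triflate 9 and the masked hydroperoxide 12 (made from alkene 10). Inversion is required, so alcohol 8 and silyl ether 7 have the opposite configuration at this carbon. The forward reaction has to beat E2 elimination at a secondary ring carbon; this is the weakest point before the key step.

**7 ⇒ 3 + 6.** The bond between the ring sp2 carbon (C3 of the target) and the first chain methylene is cut to alkenyl triflate 3 and alkylzinc 6 (from iodide 5 and chloride 4). The cut is made there because an enol triflate is what an enolisation delivers directly, and Negishi coupling forms sp2–sp3 bonds without disturbing a silyl ether or a silylalkyne.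

**3 ⇒ 1.** Triflate 3 comes from enolate 2 of ketone 1. Ketone 1 has a mirror plane through C1 and C4, so enolisation toward one side by a chiral lithium amide creates the C4 stereocenter (C6 of the target) without forming any bond at that carbon.

## Alternatives that were turned down

**Alternative 1: ring-closing metathesis of an acyclic allylic peroxyketal.** The disconnection is C4–C5, taken as a C4=C5 alkene of a 3,6-dihydro-1,2-dioxine. The O1–O2 bridge and both flanking carbons are first assembled as the acyclic mixed peroxyketal A2, in which C3 carries a vinyl group and C6 an enoate-terminated alkenyl group. In the forward key step a second-generation Hoveyda–Grubbs catalyst closes A2 to dihydrodioxine A1.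
- For: the two halves are made separately, the methoxy group is in place before the ring forms, and the C6 stereocenter is installed on an open chain. On that last point it is stronger than the chosen route, where the displacement is on a ring and elimination competes.
- Against: A1 has an extra C4=C5 bond that must be saturated without touching the O–O bond or the silylalkyne, which leaves diimide as almost the only option and adds a step. The allylic peroxide and allylic peroxyketal in A2 and A1 ionise easily and isomerise under base or metal catalysis to γ-hydroxy enones. Ruthenium carbenes are not innocent toward peroxides. The intermolecular formation of the hindered mixed peroxyketal A2 is an unfavourable equilibrium with no control at C3.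
- Comparison: the chosen strategy gives the saturated ring directly with C8 at the aldehyde level, and pays for this with a harder SN2.

**Alternative 2: oxetane opening with H2O2 forming both C–O bonds.** Both C–O bonds of the peroxide are disconnected to H2O2: C3–O2 from a dimethyl ketal and C6–O1 from an oxetane. The precursor is ketal–oxetane A4. In the forward key step H2O2 and Me3SiOTf convert the ketal into a hydroperoxy ketal, whose terminal oxygen opens the activated (R)-oxetane at C6 with inversion to give dioxane alcohol A3.
- For: H2O2 itself is the O–O source, no hydroperoxide is isolated, the methoxy ketal forms in the same operation, and no ozone is used on an advanced intermediate. In peroxide handling it is shorter than the chosen route, which needs a masked hydroperoxide, an unmasking and a later hydroperoxy-to-methoxy exchange.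
- Against: the order of events is not under control. H2O2 can open the activated oxetane intermolecularly, the ketal can lose both methoxy groups to a gem-dihydroperoxide, and Lewis-acid opening at a secondary carbon has SN1 character that would erode C6. The enantiopure 2-substituted oxetane A4 needs several steps of its own. A3 is a primary alcohol, two oxidations away from the acid in the presence of the peroxyketal.
- Comparison: the chosen route fixes C6 by a plain SN2 before any ring forms and releases C8 one oxidation from the acid, so the overall step count is no worse and the stereochemical argument is cleaner.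

**Alternative 3: diyne linchpin with an alkyne as latent ketal carbon.** C3–O2 and C3–OMe are both disconnected to an internal alkyne, so C3 is an sp carbon in hydroperoxy diyne A6, whose chain comes from a 1,5-diyne alkylated at both ends. In the forward key step Hg(OTf)2 (divalent mercury) in methanol activates the alkyne, the C6 hydroperoxide adds 6-exo-dig at C3, and methanol adds to the resulting peroxycarbenium ion to give dioxane A5.
- For: the carbon assembly by two acetylide alkylations is more convergent than the cyclohexanone route, and C3 arrives at the ketal level with its methoxy group in one step. On step count to the ring it is probably the shortest of all.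
- Against: addition of a hydroperoxide to a metal-activated alkyne is not an established reaction class. The intermediate 3-alkylidene-1,2-dioxane is a vinyl peroxide, a class that rearranges by O–O cleavage. The internal alkyne is electronically unbiased, so 7-endo attack and intermolecular addition of methanol at either carbon compete. The second, silylated alkyne and the peroxide itself are exposed to the mercury salt. A5 still needs deprotection and two oxidations.
- Comparison: in the chosen key step the regiochemistry is decided by the substitution pattern of the alkene, and the capture of a carbonyl oxide by a tethered hydroperoxide is known reactivity.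

Key step: step 9

Remarks on the chemistry:
- The (S,S)-enantiomer of lithium bis(1-phenylethyl)amide is taken to give the (R)-enolate 2, by analogy with the sense of induction of this base class on 4-substituted cyclohexanones; if the sense is the reverse, the (R,R)-amide is used.
- Silane 4 is taken to be a catalogue compound; otherwise it is one C-silylation away from 5-chloropent-1-yne.

## Route

Step 1
Reactants: 1 4-(tert-butyldimethylsilyloxy)cyclohexan-1-one
Product: 3 (R)-4-(tert-butyldimethylsilyloxy)cyclohex-1-en-1-yl trifluoromethanesulfonate, via lithium enolate 2 (not isolated)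
Conditions: (S,S)-bis(1-phenylethyl)amine, n-BuLi, LiCl, THF, −78 °C (1.15 equiv of amide); then PhNTf2, −78 → 0 °C
Reagents that add atoms: N-phenylbis(trifluoromethanesulfonimide), O=S(=O)(N(c1ccccc1)S(=O)(=O)C(F)(F)F)C(F)(F)F
Why: Enantioselective deprotonation: the C2-symmetric lithium amide distinguishes the two enantiotopic axial α-protons of the mirror-symmetric ketone, so C4 becomes a stereocenter (R) in enolate 2 once the symmetry is broken. O-Sulfonylation with PhNTf2 (enol triflate formation) fixes the enolate as 3 without touching C4; the slight excess of base leaves no ketone that could equilibrate the enolate.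

Step 2
Reactants: 4 (5-chloropent-1-yn-1-yl)trimethylsilane
Product: 5 (5-iodopent-1-yn-1-yl)trimethylsilane
Conditions: NaI, acetone, reflux
Reagents that add atoms: sodium iodide, [Na+].[I-]
Why: Finkelstein exchange at a primary carbon, driven by precipitation of NaCl; the iodide is needed for clean zinc insertion.

Step 3
Reactants: 5 (5-iodopent-1-yn-1-yl)trimethylsilane; 3 (R)-4-(tert-butyldimethylsilyloxy)cyclohex-1-en-1-yl trifluoromethanesulfonate
Product: 7 tert-butyldimethyl{[(1R)-4-[5-(trimethylsilyl)pent-4-yn-1-yl]cyclohex-3-en-1-yl]oxy}silane, via alkylzinc iodide 6 (not isolated)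
Conditions: Zn dust (activated with BrCH2CH2Br and Me3SiCl), LiCl, THF, 40 °C; then 3, Pd(PPh3)4 (5 mol %), THF, rt → 45 °C
Reagents that add atoms: none
Why: Zinc inserts into the primary C–I bond, and Negishi coupling of alkylzinc 6 with the alkenyl triflate forms the sp2–sp3 bond under conditions to which the silyl ether and the silylalkyne are inert. The stereocenter is remote and untouched.

Step 4
Reactants: 7 tert-butyldimethyl{[(1R)-4-[5-(trimethylsilyl)pent-4-yn-1-yl]cyclohex-3-en-1-yl]oxy}silane
Product: 8 (1R)-4-[5-(trimethylsilyl)pent-4-yn-1-yl]cyclohex-3-en-1-ol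
Conditions: camphorsulfonic acid (cat.), MeOH/CH2Cl2, 0 °C → rt
Reagents that add atoms: none
Why: Acid-catalysed methanolysis of the secondary silyl ether; fluoride is avoided because it would also cleave the alkynyl C–Si bond.

Step 5
Reactants: 8 (1R)-4-[5-(trimethylsilyl)pent-4-yn-1-yl]cyclohex-3-en-1-ol
Product: 9 (1R)-4-[5-(trimethylsilyl)pent-4-yn-1-yl]cyclohex-3-en-1-yl trifluoromethanesulfonate
Conditions: Tf2O, 2,6-lutidine, CH2Cl2, −78 °C; cold aqueous work-up, used at once
Reagents that add atoms: trifluoromethanesulfonic anhydride, O=S(=O)(OS(=O)(=O)C(F)(F)F)C(F)(F)F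
Why: O-Sulfonylation with retention at carbon; the triflate allows the following SN2 to run at low temperature and is not stored.

Step 6
Reactants: 10 2,3-dimethylbut-2-ene
Product: 12 2-hydroperoxy-2-methoxypropane, via acetone oxide 11 (not isolated)
Conditions: O3/O2, MeOH/CH2Cl2, −78 °C; N2 purge; used as a solution
Reagents that add atoms: ozone, [O-][O+]=O; methanol, CO
Why: Ozonolysis in a participating solvent: carbonyl oxide 11 is captured by methanol as the α-methoxy hydroperoxide, a hydroperoxide whose anion can be alkylated and whose ketal is later removed by mild acid.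

Step 7
Reactants: 9 (1R)-4-[5-(trimethylsilyl)pent-4-yn-1-yl]cyclohex-3-en-1-yl trifluoromethanesulfonate; 12 2-hydroperoxy-2-methoxypropane
Product: 14 (S)-4-[(2-methoxypropan-2-yl)peroxy]-1-[5-(trimethylsilyl)pent-4-yn-1-yl]cyclohex-1-ene, via potassium peroxide salt 13 (not isolated)
Conditions: 12, KOt-Bu, 18-crown-6, THF, 0 °C; then 9, −40 → 0 °C
Reagents that add atoms: none
Why: SN2 displacement: peroxide anion 13 is a strong α-effect nucleophile of low basicity, which favours substitution over E2 at the secondary carbon, and backside attack inverts the carbinol carbon from R to S. Low temperature and an ethereal solvent hold back ionisation of the triflate.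

Step 8
Reactants: 14 (S)-4-[(2-methoxypropan-2-yl)peroxy]-1-[5-(trimethylsilyl)pent-4-yn-1-yl]cyclohex-1-ene
Product: 15 (S)-4-hydroperoxy-1-[5-(trimethylsilyl)pent-4-yn-1-yl]cyclohex-1-ene
Conditions: AcOH/THF/H2O, rt
Reagents that add atoms: none
Why: Hydrolysis of the acyclic peroxyketal goes through the 2-methoxyprop-2-yl cation and breaks no bond at the stereocenter, so the (S) configuration is kept; the alkynylsilane is stable to weak acid.

Step 9
Reactants: 15 (S)-4-hydroperoxy-1-[5-(trimethylsilyl)pent-4-yn-1-yl]cyclohex-1-ene
Product: 18 2-[(3S)-6-hydroperoxy-6-[5-(trimethylsilyl)pent-4-yn-1-yl]-1,2-dioxan-3-yl]acetaldehyde (both epimers at the hydroperoxy ketal carbon), via primary ozonide 16 (not isolated), via ketone oxide 17 (not isolated)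
Conditions: O3/O2, CH2Cl2, −78 °C, Sudan Red 7B end point; N2 purge, warm to rt; no reductant
Reagents that add atoms: ozone, [O-][O+]=O
Why: Ozone adds as a 1,3-dipole to the electron-rich trisubstituted alkene, the only site that reacts at −78 °C, to give primary ozonide 16. Cycloreversion of 16 places the carbonyl oxide on the fully substituted carbon (C3 of the target), which carries two alkyl groups and lies one bond further from the electron-withdrawing hydroperoxide than C8, and leaves C8 as an aldehyde in 17. The O–H of the C6 hydroperoxide then adds across the carbonyl oxide: its terminal oxygen bonds to C3 while the proton passes to the terminal oxygen of the carbonyl oxide, a 6-exo-trig closure that forms bond C3–O2 and the 1,2-dioxane. The closest known reaction type is the ozonolysis of unsaturated hydroperoxides, in which the tethered OOH captures the carbonyl oxide to give hydroperoxy-substituted 1,2-dioxolanes and 1,2-dioxanes. No stereocenter is controlled here: C6 is carried from 15, and C3 forms as both epimers, which converge in step 11. The selectivity that matters is capture by OOH against [3+2] recombination of the carbonyl oxide with the tethered C8 aldehyde; addition of a protic O–H through a chair-like six-membered array is expected to be faster than formation of the strained bicyclic ozonide, and the non-nucleophilic solvent offers no third partner. The silylalkyne is far less reactive toward ozone than the alkene, and the indicator dye stops the gas flow at the end point.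

Step 10
Reactants: 18 2-[(3S)-6-hydroperoxy-6-[5-(trimethylsilyl)pent-4-yn-1-yl]-1,2-dioxan-3-yl]acetaldehyde
Product: 19 2-[(3S)-6-hydroperoxy-6-[5-(trimethylsilyl)pent-4-yn-1-yl]-1,2-dioxan-3-yl]acetic acid
Conditions: NaClO2, NaH2PO4, 2-methylbut-2-ene, t-BuOH/H2O, 0 °C → rt (crude 18)
Reagents that add atoms: sodium chlorite, [Na+].[O-]Cl=O
Why: Pinnick oxidation converts the aldehyde to the acid at about pH 4, where neither β-elimination of the peroxide nor ionisation of the hydroperoxy ketal is expected; 2-methylbut-2-ene removes HOCl.

Step 11
Reactants: 19 2-[(3S)-6-hydroperoxy-6-[5-(trimethylsilyl)pent-4-yn-1-yl]-1,2-dioxan-3-yl]acetic acid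
Product: 20 methyl 2-[(3S,6R)-6-methoxy-6-[5-(trimethylsilyl)pent-4-yn-1-yl]-1,2-dioxan-3-yl]acetate
Conditions: HCl (0.2 M) in MeOH, 0 °C → rt
Reagents that add atoms: methanol, CO
Why: Acid ionises the hydroperoxy ketal to the ring peroxycarbenium ion and methanol adds; the reversible exchange should settle on the epimer with axial OMe (anomeric effect) and both carbon substituents equatorial, which is the (6R) configuration. Fischer esterification of the acid runs in the same solution, and no ketone is present yet that could take up the released H2O2.

Step 12
Reactants: 20 methyl 2-[(3S,6R)-6-methoxy-6-[5-(trimethylsilyl)pent-4-yn-1-yl]-1,2-dioxan-3-yl]acetate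
Product: 21 methyl 2-[(3S,6R)-6-methoxy-6-(pent-4-yn-1-yl)-1,2-dioxan-3-yl]acetate
Conditions: K2CO3, MeOH, 0 °C
Reagents that add atoms: none
Why: Methoxide-induced protodesilylation of the alkynylsilane; the methyl ester is unchanged in methanol, and at 0 °C the weak base should not open the β-peroxy ester.

Step 13
Reactants: 22 undec-10-en-2-one
Product: 24 9-oxodecanal, via ozonide 23 (not isolated)
Conditions: O3/O2, CH2Cl2, −78 °C; then PPh3, −78 °C → rt
Reagents that add atoms: ozone, [O-][O+]=O
Why: Ozonolysis with reductive work-up: the terminal alkene is cleaved, ozonide 23 is reduced by PPh3 to the aldehyde, and the ketone is unaffected.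

Step 14
Reactants: 24 9-oxodecanal
Product: 25 (E)-11-iodoundec-10-en-2-one
Conditions: CrCl2, CHI3, THF/1,4-dioxane, 0 °C → rt
Reagents that add atoms: iodoform, IC(I)I
Why: Takai olefination: the geminal dichromium species from CHI3 adds to the aldehyde much faster than to the ketone and eliminates to the (E)-iodoalkene; dioxane as cosolvent favours the E isomer.

Step 15
Reactants: 21 methyl 2-[(3S,6R)-6-methoxy-6-(pent-4-yn-1-yl)-1,2-dioxan-3-yl]acetate; 25 (E)-11-iodoundec-10-en-2-one
Product: 26 methyl 2-[(3S,6R)-6-methoxy-6-[(6E)-15-oxohexadec-6-en-4-yn-1-yl]-1,2-dioxan-3-yl]acetate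
Conditions: Pd(PPh3)4 (5 mol %), CuI (10 mol %), i-Pr2NH, THF, rt
Reagents that add atoms: none
Why: Sonogashira coupling joins the sp and sp2 carbons at room temperature with retention of the alkene geometry. A dialkyl peroxyketal without O–H is expected to tolerate zerovalent palladium and CuI for the short reaction time, and the methyl ketone is inert.

Step 16
Reactants: 26 methyl 2-[(3S,6R)-6-methoxy-6-[(6E)-15-oxohexadec-6-en-4-yn-1-yl]-1,2-dioxan-3-yl]acetate
Product: 27 2-[(3S,6R)-6-methoxy-6-[(6E)-15-oxohexadec-6-en-4-yn-1-yl]-1,2-dioxan-3-yl]acetic acid
Conditions: LiOH, THF/H2O, 0 °C; then dilute HCl to pH 4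
Reagents that add atoms: lithium hydroxide, [Li+].[OH-]
Why: Saponification: hydroxide attacks the ester carbonyl faster than it removes the α-proton, and once the carboxylate has formed, E1cB opening of the β-peroxy unit is suppressed. Brief, mild acidification gives the acid without ionising the ketal.

## Compound list

1 | 4-(tert-butyldimethylsilyloxy)cyclohexan-1-one | CC(C)(C)[Si](C)(C)OC1CCC(=O)CC1 | starting material
2 | lithium (R)-4-(tert-butyldimethylsilyloxy)cyclohex-1-en-1-olate | [Li]OC1=CC[C@H](O[Si](C)(C)C(C)(C)C)CC1 | intermediate
3 | (R)-4-(tert-butyldimethylsilyloxy)cyclohex-1-en-1-yl trifluoromethanesulfonate | O=S(=O)(OC1=CC[C@H](O[Si](C)(C)C(C)(C)C)CC1)C(F)(F)F | intermediate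
4 | (5-chloropent-1-yn-1-yl)trimethylsilane | C[Si](C)(C)C#CCCCCl | starting material
5 | (5-iodopent-1-yn-1-yl)trimethylsilane | C[Si](C)(C)C#CCCCI | intermediate
6 | [5-(trimethylsilyl)pent-4-yn-1-yl]zinc iodide | C[Si](C)(C)C#CCCC[Zn]I | intermediate
7 | tert-butyldimethyl{[(1R)-4-[5-(trimethylsilyl)pent-4-yn-1-yl]cyclohex-3-en-1-yl]oxy}silane | C[Si](C)(C)C#CCCCC1=CC[C@H](O[Si](C)(C)C(C)(C)C)CC1 | intermediate
8 | (1R)-4-[5-(trimethylsilyl)pent-4-yn-1-yl]cyclohex-3-en-1-ol | C[Si](C)(C)C#CCCCC1=CC[C@H](O)CC1 | intermediate
9 | (1R)-4-[5-(trimethylsilyl)pent-4-yn-1-yl]cyclohex-3-en-1-yl trifluoromethanesulfonate | C[Si](C)(C)C#CCCCC1=CC[C@H](OS(=O)(=O)C(F)(F)F)CC1 | intermediate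
10 | 2,3-dimethylbut-2-ene | CC(C)=C(C)C | starting material
11 | propan-2-one O-oxide (acetone oxide) | CC(C)=[O+][O-] | intermediate
12 | 2-hydroperoxy-2-methoxypropane (2-methoxyprop-2-yl hydroperoxide) | COC(C)(C)OO | intermediate
13 | potassium 2-methoxypropan-2-yl peroxide | [K+].COC(C)(C)O[O-] | intermediate
14 | (S)-4-[(2-methoxypropan-2-yl)peroxy]-1-[5-(trimethylsilyl)pent-4-yn-1-yl]cyclohex-1-ene | C[Si](C)(C)C#CCCCC1=CC[C@@H](OOC(C)(C)OC)CC1 | intermediate
15 | (S)-4-hydroperoxy-1-[5-(trimethylsilyl)pent-4-yn-1-yl]cyclohex-1-ene | C[Si](C)(C)C#CCCCC1=CC[C@@H](OO)CC1 | intermediate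
16 | (6S)-6-hydroperoxy-3a-[5-(trimethylsilyl)pent-4-yn-1-yl]hexahydro-1,2,3-benzotrioxole (primary ozonide, ring-fusion carbons unassigned) | C[Si](C)(C)C#CCCCC12CC[C@H](OO)CC1OOO2 | intermediate
17 | (3S)-3-hydroperoxy-6-oxo-11-(trimethylsilyl)undec-10-ynal 6-O-oxide (ketone oxide) | C[Si](C)(C)C#CCCCC(=[O+][O-])CC[C@H](OO)CC=O | intermediate
18 | 2-[(3S)-6-hydroperoxy-6-[5-(trimethylsilyl)pent-4-yn-1-yl]-1,2-dioxan-3-yl]acetaldehyde (both epimers at the hydroperoxy ketal carbon) | OOC1(CCCC#C[Si](C)(C)C)CC[C@@H](CC=O)OO1 | intermediate
19 | 2-[(3S)-6-hydroperoxy-6-[5-(trimethylsilyl)pent-4-yn-1-yl]-1,2-dioxan-3-yl]acetic acid (both epimers at the hydroperoxy ketal carbon) | OOC1(CCCC#C[Si](C)(C)C)CC[C@@H](CC(=O)O)OO1 | intermediate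
20 | methyl 2-[(3S,6R)-6-methoxy-6-[5-(trimethylsilyl)pent-4-yn-1-yl]-1,2-dioxan-3-yl]acetate | CO[C@@]1(CCCC#C[Si](C)(C)C)CC[C@@H](CC(=O)OC)OO1 | intermediate
21 | methyl 2-[(3S,6R)-6-methoxy-6-(pent-4-yn-1-yl)-1,2-dioxan-3-yl]acetate | CO[C@@]1(CCCC#C)CC[C@@H](CC(=O)OC)OO1 | intermediate
22 | undec-10-en-2-one | CC(=O)CCCCCCCC=C | starting material
23 | 9-(1,2,4-trioxolan-3-yl)nonan-2-one | CC(=O)CCCCCCCC1OCOO1 | intermediate
24 | 9-oxodecanal | CC(=O)CCCCCCCC=O | intermediate
25 | (E)-11-iodoundec-10-en-2-one | CC(=O)CCCCCCC/C=C/I | intermediate
26 | methyl 2-[(3S,6R)-6-methoxy-6-[(6E)-15-oxohexadec-6-en-4-yn-1-yl]-1,2-dioxan-3-yl]acetate | CO[C@@]1(CCCC#C/C=C/CCCCCCCC(C)=O)CC[C@@H](CC(=O)OC)OO1 | intermediate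
27 | 2-[(3S,6R)-6-methoxy-6-[(6E)-15-oxohexadec-6-en-4-yn-1-yl]-1,2-dioxan-3-yl]acetic acid | CO[C@@]1(CCCC#C/C=C/CCCCCCCC(C)=O)CC[C@@H](CC(=O)O)OO1 | target

## Step count and least certain steps

Total step count: 16. Longest linear sequence: 12 steps (1 → 27 through steps 1, 3, 4, 5, 7, 8, 9, 10, 11, 12, 15, 16).

**Step 9 (key step).**
- Risk: recombination of the carbonyl oxide with the tethered aldehyde to a bicyclic ozonide, because both partners stay in one molecule after cleavage of a ring alkene. Cycloreversion of the primary ozonide in the opposite sense, followed by five-ring capture at C8, would also divert material, as would intermolecular capture leading to oligomers.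
- Fallback: sets out from 14 and returns at 20; it closes the ring by peroxyhemiketalisation instead of carbonyl oxide capture. Ozonolysis of 14 in CH2Cl2/MeOH with Me2S work-up makes both senses of fragmentation converge on (3S)-3-[(2-methoxypropan-2-yl)peroxy]-6-oxo-11-(trimethylsilyl)undec-10-ynal F1. Pinnick oxidation gives (3S)-3-[(2-methoxypropan-2-yl)peroxy]-6-oxo-11-(trimethylsilyl)undec-10-ynoic acid F2. Methanolic HCl then unmasks the hydroperoxide, which adds to the C3 ketone, exchanges OH for OMe under the same thermodynamic control and esterifies the acid to give 20. The price is a β-peroxy aldehyde that must be oxidised without delay.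

**Step 7.**
- Risk: E2 elimination to the conjugated diene, and ionisation of the triflate with participation of the homoallylic alkene, which would return material with retained or scrambled configuration.
- Fallback: sets out from 8 and returns at 14. Alcohol 8 is converted with MsCl and Et3N into (1R)-4-[5-(trimethylsilyl)pent-4-yn-1-yl]cyclohex-3-en-1-yl methanesulfonate F3. This far less ionising sulfonate is displaced by salt 13 with 18-crown-6 in DMF at room temperature, where only the bimolecular pathway is open.

**Step 1.**
- Risk: incomplete enantiotopic discrimination, or erosion by proton exchange between enolate and ketone during the slow triflation; the enantiomeric purity set here cannot easily be raised later.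
- Fallback: sets out from 1 and returns at 3. The same amide is used under internal-quench conditions with Me3SiCl at −100 °C, which traps each enolate as it forms and gives tert-butyldimethyl{[(1R)-4-(trimethylsilyloxy)cyclohex-3-en-1-yl]oxy}silane F4. MeLi in THF then regenerates enolate 2 free of amine and ketone, and PhNTf2 gives 3.

**Step 11.**
- Risk: acid strong enough for Fischer esterification may fragment the protonated hydroperoxide (Hock or Criegee type cleavage) or leave the C3 equilibration incomplete.
- Fallback: sets out from 19 and returns at 20; it separates the two tasks. Me3SiCHN2 in MeOH/toluene at 0 °C esterifies the acid without alkylating the hydroperoxide and gives methyl 2-[(3S)-6-hydroperoxy-6-[5-(trimethylsilyl)pent-4-yn-1-yl]-1,2-dioxan-3-yl]acetate F5. The ketal exchange is then run with catalytic TsOH in MeOH, as mildly and for as long as the equilibration needs.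

**Step 15.**
- Risk: one-electron cleavage of the O–O bond by monovalent copper, insertion of zerovalent palladium into it, or amine-induced cleavage at the peroxide-bearing CH.
- Fallback: sets out from 21 and returns at 26; it uses neither copper nor amine. Bu3SnNEt2 in toluene at 50 °C converts the terminal alkyne into methyl 2-[(3S,6R)-6-methoxy-6-[5-(tributylstannyl)pent-4-yn-1-yl]-1,2-dioxan-3-yl]acetate F6. Stille coupling with 25 (Pd2(dba)3, AsPh3, NMP, rt) gives 26.

**Step 16.**
- Risk: hydroxide-induced E1cB opening of the β-peroxy ester or Kornblum–DeLaMare cleavage before the ester is hydrolysed.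
- Fallback: sets out from 19 and ends at 27; there is no ester to hydrolyse. Brief treatment of 19 with pyridinium p-toluenesulfonate in MeOH at 0 °C, where ketal exchange outruns esterification, gives 2-[(3S,6R)-6-methoxy-6-[5-(trimethylsilyl)pent-4-yn-1-yl]-1,2-dioxan-3-yl]acetic acid F7. K2CO3 in MeOH gives 2-[(3S,6R)-6-methoxy-6-(pent-4-yn-1-yl)-1,2-dioxan-3-yl]acetic acid F8. Sonogashira coupling of F8 with 25 in the presence of excess i-Pr2NH gives 27 directly; the carboxylate resists α-deprotonation throughout.

## Further compounds

F1 | step 9 | (3S)-3-[(2-methoxypropan-2-yl)peroxy]-6-oxo-11-(trimethylsilyl)undec-10-ynal | C[Si](C)(C)C#CCCCC(=O)CC[C@H](OOC(C)(C)OC)CC=O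
F2 | step 9 | (3S)-3-[(2-methoxypropan-2-yl)peroxy]-6-oxo-11-(trimethylsilyl)undec-10-ynoic acid | C[Si](C)(C)C#CCCCC(=O)CC[C@H](OOC(C)(C)OC)CC(=O)O
F3 | step 7 | (1R)-4-[5-(trimethylsilyl)pent-4-yn-1-yl]cyclohex-3-en-1-yl methanesulfonate | C[Si](C)(C)C#CCCCC1=CC[C@H](OS(C)(=O)=O)CC1
F4 | step 1 | tert-butyldimethyl{[(1R)-4-(trimethylsilyloxy)cyclohex-3-en-1-yl]oxy}silane | C[Si](C)(C)OC1=CC[C@H](O[Si](C)(C)C(C)(C)C)CC1
F5 | step 11 | methyl 2-[(3S)-6-hydroperoxy-6-[5-(trimethylsilyl)pent-4-yn-1-yl]-1,2-dioxan-3-yl]acetate | OOC1(CCCC#C[Si](C)(C)C)CC[C@@H](CC(=O)OC)OO1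
F6 | step 15 | methyl 2-[(3S,6R)-6-methoxy-6-[5-(tributylstannyl)pent-4-yn-1-yl]-1,2-dioxan-3-yl]acetate | CO[C@@]1(CCCC#C[Sn](CCCC)(CCCC)CCCC)CC[C@@H](CC(=O)OC)OO1
F7 | step 16 | 2-[(3S,6R)-6-methoxy-6-[5-(trimethylsilyl)pent-4-yn-1-yl]-1,2-dioxan-3-yl]acetic acid | CO[C@@]1(CCCC#C[Si](C)(C)C)CC[C@@H](CC(=O)O)OO1
F8 | step 16 | 2-[(3S,6R)-6-methoxy-6-(pent-4-yn-1-yl)-1,2-dioxan-3-yl]acetic acid | CO[C@@]1(CCCC#C)CC[C@@H](CC(=O)O)OO1
A1 | alternative 1 | methyl 2-[(3R)-6-methoxy-6-[5-(triisopropylsilyl)pent-4-yn-1-yl]-3,6-dihydro-1,2-dioxin-3-yl]acetate (both epimers at the ketal carbon) | COC1(CCCC#C[Si](C(C)C)(C(C)C)C(C)C)C=C[C@@H](CC(=O)OC)OO1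
A2 | alternative 1 | dimethyl (2E,4R)-4-{[3-methoxy-8-(triisopropylsilyl)oct-1-en-7-yn-3-yl]peroxy}hex-2-enedioate | COC(=O)/C=C/[C@@H](CC(=O)OC)OOC(OC)(C=C)CCCC#C[Si](C(C)C)(C(C)C)C(C)C
A3 | alternative 2 | 2-[(3S,6R)-6-methoxy-6-[5-(trimethylsilyl)pent-4-yn-1-yl]-1,2-dioxan-3-yl]ethan-1-ol | CO[C@@]1(CCCC#C[Si](C)(C)C)CC[C@@H](CCO)OO1
A4 | alternative 2 | (2R)-2-[3,3-dimethoxy-8-(trimethylsilyl)oct-7-yn-1-yl]oxetane | COC(OC)(CCCC#C[Si](C)(C)C)CC[C@@H]1CCO1
A5 | alternative 3 | tert-butyl{2-[(3S,6R)-6-methoxy-6-[5-(triisopropylsilyl)pent-4-yn-1-yl]-1,2-dioxan-3-yl]ethoxy}diphenylsilane | CO[C@@]1(CCCC#C[Si](C(C)C)(C(C)C)C(C)C)CC[C@@H](CCO[Si](c2ccccc2)(c2ccccc2)C(C)(C)C)OO1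
A6 | alternative 3 | tert-butyl{[(3S)-3-hydroperoxy-11-(triisopropylsilyl)undeca-6,10-diyn-1-yl]oxy}diphenylsilane | CC(C)[Si](C(C)C)(C(C)C)C#CCCC#CCC[C@H](OO)CCO[Si](c1ccccc1)(c1ccccc1)C(C)(C)C
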